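**Strategy.** The target is an acetophenone whose acetyl-bearing carbon C1 and chain-bearing carbon C6 are adjacent on a benzene ring carrying oxygen at C2 and C4. That ortho pair is cut back to the two carbons of 3,5-dimethoxybenzyne. In one operation the aryne inserts into the bond between the carbonyl carbon and the alpha carbon of an alpha-alkylated beta-keto sulfone, so the C1–acetyl bond and the C6–C1' bond of the side chain form together, with the regiochemistry dictated by the methoxy group next to the triple bond. The precursors are an ortho-silylaryl triflate made from 3,5-dimethoxyphenol and a phenylsulfonylacetone carrying the complete 9-phenylnonyl chain; desulfonylation and demethylation finish the synthesis.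

Key step: step 6

Remark: the target is achiral; the sulfone-bearing carbon of the keto sulfone and of the insertion product is carried as the racemate and loses its stereogenicity on desulfonylation, and phenylmagnesium bromide is taken as the commercial THF solution.

**Step 1**
Reactants: 1 3,5-dimethoxyphenol
Product: 2 2-bromo-3,5-dimethoxyphenol
Conditions: NBS (1.0 equiv), CH2Cl2, −78 °C to rt
Reagents that add atoms: N-bromosuccinimide, O=C1CCC(=O)N1Br
Why: Electrophilic aromatic bromination of this very electron-rich ring is fast at low temperature, and with one equivalent of NBS the site flanked by the free hydroxyl and one methoxy group should react in preference to the more crowded site between the two methoxy groups, any 4-bromo isomer being removed by chromatography.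

**Step 2**
Reactants: 2 2-bromo-3,5-dimethoxyphenol
Product: 3 (2-bromo-3,5-dimethoxyphenoxy)trimethylsilane
Conditions: HMDS, THF, 70 °C; volatiles removed in vacuo
Reagents that add atoms: hexamethyldisilazane, C[Si](C)(C)N[Si](C)(C)C
Why: O-Silylation of a phenol with HMDS needs no added base and leaves only ammonia, so the moisture-sensitive aryl silyl ether should be usable directly after evaporation.

**Step 3**
Reactants: 3 (2-bromo-3,5-dimethoxyphenoxy)trimethylsilane
Product: 6 3,5-dimethoxy-2-(trimethylsilyl)phenyl trifluoromethanesulfonate, via ortho-lithiated aryl silyl ether 4 (not isolated), via lithium 2-silylphenoxide 5 (not isolated)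
Conditions: n-BuLi, THF, −100 to −78 °C; then Tf2O, −100 °C to rt
Reagents that add atoms: trifluoromethanesulfonic anhydride, O=S(=O)(OS(=O)(=O)C(F)(F)F)C(F)(F)F
Why: Bromine–lithium exchange places a carbanion next to the O–Si bond, so a 1,3 oxygen-to-carbon silyl shift (retro-Brook rearrangement) should give the ortho-silyl phenoxide, which Tf2O traps on oxygen.

**Step 4**
Reactants: 7 1,9-dibromononane; 8 phenylmagnesium bromide
Product: 9 (9-bromononyl)benzene
Conditions: Li2CuCl4 (3 mol%), THF, −10 °C to rt; 7 in threefold excess
Reagents that add atoms: none
Why: Copper-catalysed cross-coupling of an aryl Grignard reagent with a primary alkyl bromide (Kochi-type coupling) should give the mono-arylated bromide, the excess of dibromide keeping double arylation low and being recovered by distillation.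

**Step 5**
Reactants: 10 1-(phenylsulfonyl)propan-2-one; 9 (9-bromononyl)benzene
Product: 11 12-phenyl-3-(phenylsulfonyl)dodecan-2-one (racemic)
Conditions: K2CO3, DMF, 60 °C; 10 in slight excess
Reagents that add atoms: none
Why: The methylene between carbonyl and sulfonyl is acidic enough for carbonate, and the soft enolate should undergo C-selective SN2 alkylation by the primary bromide, the slight excess of 10 suppressing dialkylation; the new stereocentre forms racemic and is not retained in the target.

**Step 6**
Reactants: 6 3,5-dimethoxy-2-(trimethylsilyl)phenyl trifluoromethanesulfonate; 11 12-phenyl-3-(phenylsulfonyl)dodecan-2-one (racemic)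
Product: 14 1-[2,4-dimethoxy-6-(10-phenyl-1-(phenylsulfonyl)decyl)phenyl]ethanone (racemic), via 3,5-dimethoxybenzyne 12 (not isolated), via caesium benzocyclobutenoxide 13 (not isolated)
Conditions: CsF (2.5 equiv), MeCN, 80 °C; 6 in slight excess
Reagents that add atoms: none
Why: Fluoride removes the silyl group of 6 and triflate departs to give aryne 12, to which the caesium enolate of 11 adds through its sulfone-bearing carbon at the aryne carbon remote from the flanking methoxy group, leaving the aryl anion on the carbon next to that oxygen. The aryl anion then attacks the neighbouring acetyl carbonyl (4-exo-trig) to give the transient benzocyclobutenoxide 13, whose strained ring opens by retro-aldol-type fragmentation to a sulfonyl-stabilised benzylic carbanion that is protonated by further 11 or on work-up. The closest known reaction type is the fluoride-triggered acyl-alkylation of arynes with beta-keto esters and beta-keto sulfones, alpha-substituted ones included. No ring remains in the product, the four-membered ring of 13 serving only as a relay between the two new bonds. The one new stereocentre, the benzylic carbon bearing the sulfone, forms racemic and needs no control because step 7 removes it. The selectivity the step needs is the regiochemistry of aryne attack, which the methoxy group beside the triple bond secures by distorting the aryne and stabilising the adjacent anion inductively, so that the acetyl group ends up between a methoxy group and the chain.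

**Step 7**
Reactants: 14 1-[2,4-dimethoxy-6-(10-phenyl-1-(phenylsulfonyl)decyl)phenyl]ethanone (racemic)
Product: 15 1-[2,4-dimethoxy-6-(10-phenyldecyl)phenyl]ethanone
Conditions: Mg turnings, MeOH/THF, rt to 50 °C; aq. NH4Cl
Reagents that add atoms: none
Why: Electron transfer from magnesium to the benzylic aryl sulfone should cleave the C–S bond to sulfinate and a benzylic radical or anion that methanol protonates (reductive desulfonylation), while the acetyl group, twisted out of conjugation by its two ortho substituents, is a poor electron acceptor and should survive.

**Step 8**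
Reactants: 15 1-[2,4-dimethoxy-6-(10-phenyldecyl)phenyl]ethanone
Product: 17 1-[2,4-dihydroxy-6-(10-phenyldecyl)phenyl]ethanone, via bis(dibromoboryl) aryl ether 16 (not isolated)
Conditions: BBr3 (excess), CH2Cl2, −78 °C to rt; then H2O
Reagents that add atoms: none
Why: BBr3 coordinates each ether oxygen and bromide removes the methyl group by SN2 (Lewis-acid ether cleavage), the ortho methoxy group reacting first with chelation help from the acetyl oxygen and the para one with excess reagent at room temperature, and hydrolysis of 16 should free both phenols while ketone, chain and terminal phenyl ring stay untouched.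

**Compound list**

1 | 3,5-dimethoxyphenol | COc1cc(O)cc(OC)c1 | starting material
2 | 2-bromo-3,5-dimethoxyphenol | COc1cc(OC)c(Br)c(O)c1 | intermediate
3 | (2-bromo-3,5-dimethoxyphenoxy)trimethylsilane | COc1cc(OC)c(Br)c(O[Si](C)(C)C)c1 | intermediate
4 | [2,4-dimethoxy-6-(trimethylsilyloxy)phenyl]lithium | COc1cc(OC)c([Li])c(O[Si](C)(C)C)c1 | intermediate
5 | lithium 3,5-dimethoxy-2-(trimethylsilyl)phenoxide | COc1cc(OC)c([Si](C)(C)C)c([O-])c1.[Li+] | intermediate
6 | 3,5-dimethoxy-2-(trimethylsilyl)phenyl trifluoromethanesulfonate | COc1cc(OC)c([Si](C)(C)C)c(OS(=O)(=O)C(F)(F)F)c1 | intermediate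
7 | 1,9-dibromononane | BrCCCCCCCCCBr | starting material
8 | phenylmagnesium bromide | Br[Mg]c1ccccc1 | starting material
9 | (9-bromononyl)benzene | BrCCCCCCCCCc1ccccc1 | intermediate
10 | 1-(phenylsulfonyl)propan-2-one | CC(=O)CS(=O)(=O)c1ccccc1 | starting material
11 | 12-phenyl-3-(phenylsulfonyl)dodecan-2-one (racemic) | CC(=O)C(CCCCCCCCCc1ccccc1)S(=O)(=O)c1ccccc1 | intermediate
12 | 3,5-dimethoxybenzyne (1,2-didehydro-3,5-dimethoxybenzene) | COC1=CC(OC)=CC#C1 | intermediate
13 | caesium 3,5-dimethoxy-7-methyl-8-(9-phenylnonyl)-8-(phenylsulfonyl)bicyclo[4.2.0]octa-1,3,5-trien-7-olate (racemic, diastereomer mixture) | COc1cc(OC)c2c(c1)C(CCCCCCCCCc1ccccc1)(S(=O)(=O)c1ccccc1)C2(C)[O-].[Cs+] | intermediate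
14 | 1-[2,4-dimethoxy-6-(10-phenyl-1-(phenylsulfonyl)decyl)phenyl]ethanone (racemic) | CC(=O)c1c(OC)cc(OC)cc1C(CCCCCCCCCc1ccccc1)S(=O)(=O)c1ccccc1 | intermediate
15 | 1-[2,4-dimethoxy-6-(10-phenyldecyl)phenyl]ethanone | CC(=O)c1c(OC)cc(OC)cc1CCCCCCCCCCc1ccccc1 | intermediate
16 | 1-[2,4-bis(dibromoboranyloxy)-6-(10-phenyldecyl)phenyl]ethanone | CC(=O)c1c(OB(Br)Br)cc(OB(Br)Br)cc1CCCCCCCCCCc1ccccc1 | intermediate
17 | 1-[2,4-dihydroxy-6-(10-phenyldecyl)phenyl]ethanone | CC(=O)c1c(O)cc(O)cc1CCCCCCCCCCc1ccccc1 | target

**Step count.** Total: 8 steps. Longest linear sequence: 6 steps (steps 1, 2, 3, 6, 7, 8, from 1 to 17).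

**Steps most likely to fail**

Step 6. The aryl anion formed after enolate addition may pick up a proton before it closes onto the acetyl carbonyl, so that plain alpha-arylation without acyl transfer takes over; the enolate may also add to the aryne with incomplete regiocontrol. The fallback gives up the aryne and builds the same ketone by electrophilic acylation. It sets out from 9, which Mg in THF should convert into (9-phenylnonyl)magnesium bromide F1. Li2CuCl4-catalysed coupling of F1 with commercial 3,5-dimethoxybenzyl bromide should give 1,3-dimethoxy-5-(10-phenyldecyl)benzene F2. Friedel–Crafts acetylation of F2 (acetyl chloride, SnCl4, CH2Cl2, 0 °C) is expected at the ring position ortho to the chain and para to one methoxy group, the usual site for 5-alkylresorcinol dimethyl ethers, and the route is rejoined at 15.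

Step 7. Electron transfer to the acetyl carbonyl (reduction to the carbinol or pinacol coupling) may compete with cleavage of the C–S bond, or the cleavage may stall. The fallback takes the carbonyl out of play first. It sets out from 14, which LiAlH4 in THF at 0 °C should reduce to 1-[2,4-dimethoxy-6-(10-phenyl-1-(phenylsulfonyl)decyl)phenyl]ethanol F3. With no carbonyl left, Mg in MeOH should remove the sulfone to give 1-[2,4-dimethoxy-6-(10-phenyldecyl)phenyl]ethanol F4. Oxidation of F4 with Dess–Martin periodinane in CH2Cl2 restores the ketone and comes back to the route at 15.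

Step 1. Bromination may go partly to the position between the two methoxy groups or run on to a dibromide, which erodes the supply of the aryne precursor. The fallback replaces electrophilic halogenation by carbamate-directed ortho-metalation. It sets out from 1, which diethylcarbamoyl chloride and K2CO3 in MeCN at reflux should convert into 3,5-dimethoxyphenyl diethylcarbamate F5. Treatment with s-BuLi/TMEDA in THF at −78 °C should lithiate the position between the carbamate (the stronger director) and the neighbouring methoxy group to give [2-(diethylcarbamoyloxy)-4,6-dimethoxyphenyl]lithium F6. Quenching with Me3SiCl should give 3,5-dimethoxy-2-(trimethylsilyl)phenyl diethylcarbamate F7. LiAlH4 in THF should cleave the carbamate to 3,5-dimethoxy-2-(trimethylsilyl)phenol F8 (neutral work-up to avoid protodesilylation). Triflation with Tf2O and pyridine in CH2Cl2 at 0 °C rejoins the route at 6.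

**Further compounds**

F1 | step 6 | (9-phenylnonyl)magnesium bromide | Br[Mg]CCCCCCCCCc1ccccc1
F2 | step 6 | 1,3-dimethoxy-5-(10-phenyldecyl)benzene | COc1cc(OC)cc(CCCCCCCCCCc2ccccc2)c1
F3 | step 7 | 1-[2,4-dimethoxy-6-(10-phenyl-1-(phenylsulfonyl)decyl)phenyl]ethanol (racemic, diastereomer mixture) | CC(O)c1c(OC)cc(OC)cc1C(CCCCCCCCCc1ccccc1)S(=O)(=O)c1ccccc1
F4 | step 7 | 1-[2,4-dimethoxy-6-(10-phenyldecyl)phenyl]ethanol (racemic) | CC(O)c1c(OC)cc(OC)cc1CCCCCCCCCCc1ccccc1
F5 | step 1 | 3,5-dimethoxyphenyl diethylcarbamate | CCN(CC)C(=O)Oc1cc(OC)cc(OC)c1
F6 | step 1 | [2-(diethylcarbamoyloxy)-4,6-dimethoxyphenyl]lithium | CCN(CC)C(=O)Oc1cc(OC)cc(OC)c1[Li]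
F7 | step 1 | 3,5-dimethoxy-2-(trimethylsilyl)phenyl diethylcarbamate | CCN(CC)C(=O)Oc1cc(OC)cc(OC)c1[Si](C)(C)C
F8 | step 1 | 3,5-dimethoxy-2-(trimethylsilyl)phenol | COc1cc(OC)c([Si](C)(C)C)c(O)c1
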